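## Structural features

The target, C24H18O14, consists of four benzene rings joined by three diaryl ether oxygens, with no other ring or chain. The central ring B carries oxygen on five carbons: B1–O is the ether to A1 of ring A (a 2,4,6-trihydroxyphenyl group), B4–O and B6–O are the ethers to C1 and D1 of two identical 3,4,5-trihydroxyphenyl rings C and D, B3 and B5 bear free hydroxyls, and B2 bears the only hydrogen of ring B. There is no stereocentre, so none stand next to each other, and the ether axes are not expected to be configurationally stable. The fragile groups are the eleven free phenols: the pyrogallol units of rings C and D oxidise easily, above all as phenolates, and the phloroglucinol-type rings A and B react with electrophiles at carbon. The real difficulty is twofold: three aryl C–O bonds must be made at carbons flanked by oxygen on both sides (B4, B6, A1), and the five oxygens of ring B must be told apart. The key step uses the phloroglucinol pattern of ring B (oxygen on B1, B3, B5): in the parent triol, B2, B4 and B6 are equivalent by threefold symmetry, so aryloxy groups placed on any two of them end on B4 and B6 and the third carbon becomes B2–H.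

## Logic of the disconnections

**14 ⇒ 13.** The hydroxyls on C3, C4, C5, D3, D4, D5 and A4 are masked as methyl ethers, so seven O–CH3 bonds are cut in the last forward step. The reason is that the pyrogallol rings cannot be carried as free phenols through basic and oxidative steps. The skeleton is unchanged, but seven of the eleven phenols are silenced. The forward step must cleave seven aryl methyl ethers without touching the three diaryl ether bonds.

**13 ⇒ 11 (through 12).** Ring A is cut at the A1–A6 bond, and the oxygen on A2 is joined to A6 instead. This turns the benzene ring into a six-membered lactone in which A1 lies outside the ring as an O–CH2 group. The gain is that the hindered aryl C–O bond at A1 becomes an ordinary alkyl C–O bond. The demand is that, after the lactone is opened to 12, the carbanion at the aryloxy-bearing methylene closes onto the ester carbon and the product aromatises.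

**11 ⇒ 8 + 10.** The O–CH2 bond between the B1 oxygen and the future A1 is cut. This separates the whole of ring A, as a small electrophile, from the tetra-aryl ether core. The forward alkylation must take one of the two equivalent hydroxyls on B1/B3, must not take the hydroxyl on B5, and must stop after one alkylation.

**10 ⇒ 9.** The C–Br bond of the side chain is cut, which leads back to a commercial lactone. The forward step must brominate the methyl group and not the ring.

**8 ⇒ 7.** The B2–H bond is exchanged for B2–Br. This bromine is the one halogen of the key step that was not used, so it costs nothing to carry and must only be removed reductively without harm to the ethers.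

**7 ⇒ 2 + 3 + 3 (through 6, 5 and 4).** The B4–O and B6–O bonds are cut, which are the two most hindered bonds of the target. This reduces the core to a threefold-symmetric tribromide and two equivalents of a commercial phenol. The forward step must make the electron-rich ring B the electrophile. It must also couple two different phenols through oxygen and not through carbon, and must do so twice, each time with one equivalent of 3.

**2 ⇒ 1.** Three C–Br bonds are cut, which leads to the commercial triol. The forward bromination must stop at three bromines.

## Other disconnections considered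

Alternative 1: The cut is at the C4–O and D4–O bonds, the para oxygens of the outer rings; the rings enter as aldehydes. In the forward sense, the two hydroxyls of ring-B diol A1 would each displace fluoride from a molecule of aldehyde A2 (nucleophilic aromatic substitution para to the formyl group) to give dialdehyde A3. The key step would then treat A3 with a peracid: both formyl groups become formates by Baeyer–Villiger aryl migration, and hydrolysis gives bis-phenol A4.
- In favour: every reaction type is known, the formyl group serves first as activator and then as the oxygen, and the electron-rich aryl group migrates readily. The B1 oxygen is set apart as a benzyl ether from the start, so ring A can later be attached without a statistical step. On these points of precedent and of differentiation the alternative is the better plan.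
- Against: A1 is a pentaoxygenated benzene with three kinds of oxygen substituent and would need several steps of its own, whereas the chosen plan takes the whole oxygen pattern of ring B from 1. The phenoxides of A1 are each flanked by two oxygens and should substitute slowly. The peracid can also oxidise the electron-rich rings and the new 4-hydroxy-3,5-dimethoxyphenyl units.
- Comparison: on structure the two plans make the same skeleton; on mechanism the alternative is safer; on step economy it should need roughly twice as many steps, since debenzylation, ring A and the global demethylation still follow A4.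

Alternative 2: The cut runs through ring A itself, at A2–A3 and A4–A5. Phenol A5 would be O-alkylated at an acetic acid unit, and ketene formation with cycloaddition to alkyne A7 would give cyclobutenone A6. The key step heats A6 with more A7: electrocyclic opening to a vinylketene, (2+2) addition, a second opening and a 6π closure give ring A in A8 (Danheiser benzannulation).
- In favour: the reaction type is known for alkoxyalkynes, the substitution pattern of ring A follows from the mechanism, and the A1–O bond is made by alkylation at sp3 carbon, as in the chosen plan. For the ring-forming event itself the alternative has the better precedent, because step 6 of the chosen plan is a new method.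
- Against: it addresses only ring A, the least hindered part. The B4–O and B6–O bonds and the differentiation of ring B in A5 must come from another method, such as alternative 3. Ring A costs about four operations instead of two, and its two ethyl ethers join the final deprotection.
- Comparison: on structure it demands a pre-differentiated ring B, which gives better control than step 5 but costs steps; on mechanism it is a well-understood pericyclic cascade; on step economy the chosen plan is shorter.

Alternative 3: The cut is at the same two bonds as in the chosen plan, B4–O–C1 and B6–O–D1, with reversed polarity: the ring-B oxygens are nucleophiles and the outer rings electrophiles. Fluoride would release aryne A10 from silyl triflate A9. The two phenoxides of diol A1 add at C1, remote from the 3-methoxy group, and protonation gives A11.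
- In favour: O-arylation of phenols by arynes is known, is mild, is little affected by flanking substituents on the phenoxide, and is regioselective with 3-alkoxyarynes. Both bonds form in one operation, and B1 is already differentiated. In precedent and in differentiation the alternative is the better plan; in the bonds formed it is the equal of the chosen plan.
- Against: A1 and A9 each need several steps (A9 from 3 by bromination, silylation with rearrangement, and triflation). The electron-rich phenoxide ring can also be arylated at carbon B2, and the aryl anion needs a proton source.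
- Comparison: on structure equal; on mechanism the alternative is safer; on step economy the chosen plan is clearly shorter, because it uses 1 and 3 directly. After A11, debenzylation to A5, ring A and the demethylation would still follow.

Key step: step 2

Remark: step 2 comprises two consecutive oxidation–reduction cycles, with 5 carried on crude between them; each cycle consumes one equivalent of 3, so two equivalents of 3 end up in 7.
Remark: dienones 4 and 6 are drawn as one enol tautomer each and are racemic at their sp3 carbon, which becomes planar again in the zinc step.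

## Route

**Step 1**
Reactants: 1 (phloroglucinol, benzene-1,3,5-triol)
Product: 2 2,4,6-tribromobenzene-1,3,5-triol
Conditions: Br2 (3.0 equiv), H2O, 0 °C to rt; filter, dry
Reagents that add atoms: bromine, BrBr
Why: Threefold electrophilic aromatic bromination; each free ring carbon of 1 is ortho or para to three hydroxyls, and with three equivalents of bromine the reaction should stop at 2, which is expected to separate from water.

**Step 2**
Reactants: 2 (2,4,6-tribromobenzene-1,3,5-triol); 3 (3,4,5-trimethoxyphenol, first equivalent, consumed in the first cycle)
Product: 7 2-bromo-4,6-bis(3,4,5-trimethoxyphenoxy)benzene-1,3,5-triol, via aryloxy tribromodienone 4 (not isolated), via dibromo monoaryl ether 5 (not isolated), via bis(aryloxy) dibromodienone 6 (not isolated)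
Conditions: (a) 3 (1.2 equiv), 2,6-lutidine (1.0 equiv), Bu4NBF4, (CF3)2CHOH, graphite anode, Pt cathode, undivided cell, anode held at the phenolate wave (set by cyclic voltammetry), 2 F/mol, 0 °C, argon; (b) Zn dust (1.5 equiv), AcOH, 0 °C; filter, EtOAc/H2O wash, evaporate; (c) crude 5 returned to the cell, (a) and (b) repeated with a second portion of 3 (1.2 equiv)
Reagents that add atoms: 3,4,5-trimethoxyphenol (the second equivalent of 3, consumed in the second cycle), COc1cc(O)cc(OC)c1OC
Why: Proposed new method: in each cycle one equivalent of 2,6-lutidine ionises only the strongly acidic bromophenol (2 in the first cycle, 5 in the second), and its phenolate is oxidised at graphite by two electrons, below the potential of neutral 3, to a phenoxonium ion stabilised by hexafluoroisopropanol; one molecule of neutral 3 adds through its hydroxyl oxygen to a bromine-bearing ring carbon and loses a proton, giving the racemic aryloxy bromodienone (4, then 6). Zinc in acetic acid then transfers two electrons to the tertiary C–Br bond next to the carbonyl, bromide leaves as the better of the two leaving groups, and the enol returns to the arene (5, then 7), so each cycle is a net replacement of Br by OAr on an electron-rich ring and the two cycles together build in two molecules of 3. The closest known reaction type is the anodic oxidation of 2,6-dihalophenols to ortho-aryloxy halodienones followed by zinc reduction to ortho-hydroxy diaryl ethers, which is known as a homo-coupling and as a ring closure but not as a cross-coupling of two different phenols. No ring is closed and 7 has no stereocentre. Cross-coupling should win over homo-coupling because only the bromophenol is ionised and oxidised, while its own hydroxyls, each flanked by two ring substituents, are poor nucleophiles. Attack of 3 through oxygen and not through its C2 is expected because a C–C bond would join two carbons that each carry two ortho substituents. Site selectivity is not needed in the first cycle, since the three bromine-bearing carbons of 2 are equivalent, and in the second cycle the two bromine-bearing carbons of 5 are mirror images; addition at the aryloxy-bearing carbon would only return 5 after the zinc step.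

**Step 3**
Reactants: 7 (2-bromo-4,6-bis(3,4,5-trimethoxyphenoxy)benzene-1,3,5-triol)
Product: 8 2,4-bis(3,4,5-trimethoxyphenoxy)benzene-1,3,5-triol
Conditions: H2 (1 atm), 10% Pd/C, NaOAc (1.5 equiv), MeOH, rt
Reagents that add atoms: none
Why: Catalytic hydrogenolysis of the aryl C–Br bond (hydrodehalogenation) on palladium; acetate takes up the hydrogen bromide, and methyl ethers, diaryl ethers and the arenes should not be reduced at one atmosphere and room temperature.

**Step 4**
Reactants: 9 (4-methoxy-6-methyl-2H-pyran-2-one)
Product: 10 6-(bromomethyl)-4-methoxy-2H-pyran-2-one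
Conditions: NBS (1.05 equiv), benzoyl peroxide (5 mol%), PhCF3, reflux
Reagents that add atoms: N-bromosuccinimide, O=C1CCC(=O)N1Br
Why: Wohl–Ziegler radical bromination; the 6-methyl group is allylic to the ring double bond and vinylogous to the lactone carbonyl, so hydrogen abstraction there is favoured, and radical conditions in a non-polar solvent should suppress ionic bromination at C3.

**Step 5**
Reactants: 8 (2,4-bis(3,4,5-trimethoxyphenoxy)benzene-1,3,5-triol, 1.5 equiv); 10 (6-(bromomethyl)-4-methoxy-2H-pyran-2-one, 1.0 equiv, added slowly)
Product: 11 6-{[3,5-dihydroxy-2,4-bis(3,4,5-trimethoxyphenoxy)phenoxy]methyl}-4-methoxy-2H-pyran-2-one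
Conditions: K2CO3 (1.1 equiv), DMF, 0 °C to rt, argon; unreacted 8 recovered
Reagents that add atoms: none
Why: Williamson ether synthesis by SN2 displacement at the activated primary bromide of 10. The hydroxyls on B1 and B3 are equivalent and each has one free ortho position, whereas the hydroxyl on B5 lies between two aryloxy groups, so the rapidly equilibrating phenoxides should react mainly at B1/B3; 10 as the limiting reagent should hold back a second alkylation, and the polar aprotic solvent favours oxygen over carbon (B2) alkylation.

**Step 6**
Reactants: 11 (6-{[3,5-dihydroxy-2,4-bis(3,4,5-trimethoxyphenoxy)phenoxy]methyl}-4-methoxy-2H-pyran-2-one)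
Product: 13 2-[3,5-dihydroxy-2,4-bis(3,4,5-trimethoxyphenoxy)phenoxy]-5-methoxybenzene-1,3-diol, via ring-opened keto ester 12 (not isolated)
Conditions: Mg(OMe)2 (8 equiv), MeOH, reflux, argon; then 1 M HCl, 0 °C
Reagents that add atoms: none
Why: Proposed new method: methoxide opens the lactone of 11 to the magnesium-chelated keto ester 12, whose enolate at the aryloxy-bearing methylene attacks the ester carbonyl in a six-membered Claisen (Dieckmann-type) condensation, and the resulting cyclohexenedione aromatises irreversibly to ring A; the closest known reaction type is the Mg(OMe)2-mediated Claisen recyclisation of 6-(2-oxoalkyl)-4-methoxy-2-pyranones to acylphloroglucinol monomethyl ethers, where the attacking carbon is doubly activated, whereas here it carries only the ketone and the aryloxy group. Every other closure open to 12 is four-membered or a return to 11, so the aromatic product is the only irreversible outlet.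

**Step 7**
Reactants: 13 (2-[3,5-dihydroxy-2,4-bis(3,4,5-trimethoxyphenoxy)phenoxy]-5-methoxybenzene-1,3-diol)
Product: 14 2-[3,5-dihydroxy-2,4-bis(3,4,5-trihydroxyphenoxy)phenoxy]benzene-1,3,5-triol (target)
Conditions: BBr3 (14 equiv), CH2Cl2, −78 °C to rt, argon; then H2O, 0 °C; Sephadex LH-20 (MeOH), argon
Reagents that add atoms: none
Why: Lewis-acid cleavage of aryl methyl ethers: each methoxy oxygen binds boron and bromide attacks the methyl group in an SN2 step, while the diaryl ether oxygens have no alkyl group to lose and should survive. Aqueous work-up under argon releases the eleven phenols of 14.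

## Compound list

1 | phloroglucinol (benzene-1,3,5-triol) | Oc1cc(O)cc(O)c1 | starting material
2 | 2,4,6-tribromobenzene-1,3,5-triol | Oc1c(Br)c(O)c(Br)c(O)c1Br | intermediate
3 | 3,4,5-trimethoxyphenol | COc1cc(O)cc(OC)c1OC | starting material
4 | 2,4,6-tribromo-3,5-dihydroxy-6-(3,4,5-trimethoxyphenoxy)cyclohexa-2,4-dien-1-one (racemic, formed and consumed in step 2) | O=C1C(Br)=C(O)C(Br)=C(O)C1(Br)Oc1cc(OC)c(OC)c(OC)c1 | intermediate
5 | 2,4-dibromo-6-(3,4,5-trimethoxyphenoxy)benzene-1,3,5-triol (carried on crude in step 2) | Oc1c(Br)c(O)c(Br)c(O)c1Oc1cc(OC)c(OC)c(OC)c1 | intermediate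
6 | 4,6-dibromo-3,5-dihydroxy-2,6-bis(3,4,5-trimethoxyphenoxy)cyclohexa-2,4-dien-1-one (racemic, formed and consumed in step 2) | O=C1C(Oc2cc(OC)c(OC)c(OC)c2)=C(O)C(Br)=C(O)C1(Br)Oc1cc(OC)c(OC)c(OC)c1 | intermediate
7 | 2-bromo-4,6-bis(3,4,5-trimethoxyphenoxy)benzene-1,3,5-triol | Oc1c(Br)c(O)c(Oc2cc(OC)c(OC)c(OC)c2)c(O)c1Oc1cc(OC)c(OC)c(OC)c1 | intermediate
8 | 2,4-bis(3,4,5-trimethoxyphenoxy)benzene-1,3,5-triol | Oc1cc(O)c(Oc2cc(OC)c(OC)c(OC)c2)c(O)c1Oc1cc(OC)c(OC)c(OC)c1 | intermediate
9 | 4-methoxy-6-methyl-2H-pyran-2-one | COC1=CC(=O)OC(C)=C1 | starting material
10 | 6-(bromomethyl)-4-methoxy-2H-pyran-2-one | COC1=CC(=O)OC(CBr)=C1 | intermediate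
11 | 6-{[3,5-dihydroxy-2,4-bis(3,4,5-trimethoxyphenoxy)phenoxy]methyl}-4-methoxy-2H-pyran-2-one | COC1=CC(=O)OC(COc2cc(O)c(Oc3cc(OC)c(OC)c(OC)c3)c(O)c2Oc2cc(OC)c(OC)c(OC)c2)=C1 | intermediate
12 | methyl (2E)-6-[3,5-dihydroxy-2,4-bis(3,4,5-trimethoxyphenoxy)phenoxy]-3-methoxy-5-oxohex-2-enoate (as its magnesium enolate, formed and consumed in step 6) | COC(=O)/C=C(/OC)CC(=O)COc1cc(O)c(Oc2cc(OC)c(OC)c(OC)c2)c(O)c1Oc1cc(OC)c(OC)c(OC)c1 | intermediate
13 | 2-[3,5-dihydroxy-2,4-bis(3,4,5-trimethoxyphenoxy)phenoxy]-5-methoxybenzene-1,3-diol | COc1cc(O)c(Oc2cc(O)c(Oc3cc(OC)c(OC)c(OC)c3)c(O)c2Oc2cc(OC)c(OC)c(OC)c2)c(O)c1 | intermediate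
14 | 2-[3,5-dihydroxy-2,4-bis(3,4,5-trihydroxyphenoxy)phenoxy]benzene-1,3,5-triol | Oc1cc(O)c(Oc2cc(O)c(Oc3cc(O)c(O)c(O)c3)c(O)c2Oc2cc(O)c(O)c(O)c2)c(O)c1 | target

## Step count and least certain steps

Total step count: 7. Longest linear sequence: 6 steps (1 → 2 → 7 → 8 → 11 → 13 → 14); step 4 is a one-step branch.

**Step 2 (key step, new method).** Four processes are most likely to go wrong. The nucleophile may be oxidised alongside the phenolate, because hydrogen bonding by the solvent can bring the two potentials close together. 3 may add through ring carbon, because the same solvent lowers the nucleophilicity of its oxygen. In the second cycle, addition may go to the carbon that already carries an aryloxy group, where the cationic charge is best stabilised; this would show as low conversion, since zinc returns 5. Zinc may also over-reduce 5 with loss of a ring bromine through a keto tautomer before the second cycle.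

Fallback by known chemistry, setting out from 3 and coming back at 8: commercial 1,3,5-tris(benzyloxy)benzene is iodinated twice (N-iodosuccinimide, MeCN) to 1,3,5-tris(benzyloxy)-2,4-diiodobenzene F1. F1 is coupled with two equivalents of 3 in an Ullmann diaryl ether synthesis (CuI, picolinic acid, K3PO4, DMSO, 100 °C) to 1,3,5-tris(benzyloxy)-2,4-bis(3,4,5-trimethoxyphenoxy)benzene F2. Hydrogenolysis of the three benzyl ethers (H2, Pd/C, EtOAc/MeOH) then gives 8.

**Step 6 (new method).** Most likely to go wrong: 12 is deprotonated at the more acidic methylene between the ketone and the enol ether and simply re-closes to the lactone, while the less acidic aryloxy-bearing methylene is not engaged. Reversible aldol-type addition of ring carbon B2 to the ketone could hold material back as well.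

Fallback by known chemistry, setting out from 8 and coming back at 14: an Ullmann coupling of 8 with commercial 2-iodo-1,3,5-trimethoxybenzene as the limiting reagent (CuI, picolinic acid, K3PO4, DMSO, 100 °C, argon) should give 2,4-bis(3,4,5-trimethoxyphenoxy)-5-(2,4,6-trimethoxyphenoxy)benzene-1,3-diol F3. This coupling is sensitive to ortho substitution on the phenol and should therefore spare the hydroxyl on B5. F3 is then demethylated under the conditions of step 7 to 14.

**Step 5.** Most likely to go wrong: alkylation at the B5 oxygen, which belongs to the more acidic hydroxyl, a second alkylation at the other equivalent hydroxyl, and alkylation at carbon B2 of the phloroglucinol-type phenoxide.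

Fallback, setting out from 8 and coming back at 14, in which protecting groups fix the site: iPr3SiCl and imidazole in DMF should silylate only the two open hydroxyls, giving 2,6-bis(3,4,5-trimethoxyphenoxy)-3,5-bis[(triisopropylsilyl)oxy]phenol F4. MeI and K2CO3 then cap the hydroxyl on B5, giving 2-methoxy-1,3-bis(3,4,5-trimethoxyphenoxy)-4,6-bis[(triisopropylsilyl)oxy]benzene F5. Bu4NF in THF frees the two equivalent hydroxyls, giving 5-methoxy-4,6-bis(3,4,5-trimethoxyphenoxy)benzene-1,3-diol F6. Alkylation with 10 as in step 5 gives 6-{[5-hydroxy-3-methoxy-2,4-bis(3,4,5-trimethoxyphenoxy)phenoxy]methyl}-4-methoxy-2H-pyran-2-one F7, and recyclisation as in step 6 gives 2-[5-hydroxy-3-methoxy-2,4-bis(3,4,5-trimethoxyphenoxy)phenoxy]-5-methoxybenzene-1,3-diol F8. BBr3 as in step 7 removes the extra methyl ether together with the others and gives 14. The choice between the two remaining equivalent hydroxyls of F6 stays statistical.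

**Step 7.** Most likely to go wrong: incomplete cleavage at one or more of the seven sites, and oxidation of the pyrogallol rings during aqueous work-up and chromatography of the free polyphenol.

Fallback, setting out from 13 and coming back at 14, by a derivatise–purify–release end game: the crude product of the BBr3 treatment is peracetylated (Ac2O, pyridine) to the undecaacetate of 14 F9, which should be stable to air and can be purified on silica. Acid-catalysed methanolysis (HCl in MeOH, argon) then releases 14 with only volatile by-products, so the free polyphenol needs no chromatography.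

## Further compounds

F1 | step 2 | 1,3,5-tris(benzyloxy)-2,4-diiodobenzene | Ic1c(OCc2ccccc2)cc(OCc2ccccc2)c(I)c1OCc1ccccc1
F2 | step 2 | 1,3,5-tris(benzyloxy)-2,4-bis(3,4,5-trimethoxyphenoxy)benzene | COc1cc(Oc2c(OCc3ccccc3)cc(OCc3ccccc3)c(Oc3cc(OC)c(OC)c(OC)c3)c2OCc2ccccc2)cc(OC)c1OC
F3 | step 6 | 2,4-bis(3,4,5-trimethoxyphenoxy)-5-(2,4,6-trimethoxyphenoxy)benzene-1,3-diol | COc1cc(OC)c(Oc2cc(O)c(Oc3cc(OC)c(OC)c(OC)c3)c(O)c2Oc2cc(OC)c(OC)c(OC)c2)c(OC)c1
F4 | step 5 | 2,6-bis(3,4,5-trimethoxyphenoxy)-3,5-bis[(triisopropylsilyl)oxy]phenol | COc1cc(Oc2c(O)c(Oc3cc(OC)c(OC)c(OC)c3)c(O[Si](C(C)C)(C(C)C)C(C)C)cc2O[Si](C(C)C)(C(C)C)C(C)C)cc(OC)c1OC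
F5 | step 5 | 2-methoxy-1,3-bis(3,4,5-trimethoxyphenoxy)-4,6-bis[(triisopropylsilyl)oxy]benzene | COc1cc(Oc2c(OC)c(Oc3cc(OC)c(OC)c(OC)c3)c(O[Si](C(C)C)(C(C)C)C(C)C)cc2O[Si](C(C)C)(C(C)C)C(C)C)cc(OC)c1OC
F6 | step 5 | 5-methoxy-4,6-bis(3,4,5-trimethoxyphenoxy)benzene-1,3-diol | COc1c(Oc2cc(OC)c(OC)c(OC)c2)c(O)cc(O)c1Oc1cc(OC)c(OC)c(OC)c1
F7 | step 5 | 6-{[5-hydroxy-3-methoxy-2,4-bis(3,4,5-trimethoxyphenoxy)phenoxy]methyl}-4-methoxy-2H-pyran-2-one | COC1=CC(=O)OC(COc2cc(O)c(Oc3cc(OC)c(OC)c(OC)c3)c(OC)c2Oc2cc(OC)c(OC)c(OC)c2)=C1
F8 | step 5 | 2-[5-hydroxy-3-methoxy-2,4-bis(3,4,5-trimethoxyphenoxy)phenoxy]-5-methoxybenzene-1,3-diol | COc1cc(O)c(Oc2cc(O)c(Oc3cc(OC)c(OC)c(OC)c3)c(OC)c2Oc2cc(OC)c(OC)c(OC)c2)c(O)c1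
F9 | step 7 | undecaacetate of 14 (all eleven hydroxyls as acetates) | CC(=O)Oc1cc(OC(C)=O)c(Oc2cc(OC(C)=O)c(Oc3cc(OC(C)=O)c(OC(C)=O)c(OC(C)=O)c3)c(OC(C)=O)c2Oc2cc(OC(C)=O)c(OC(C)=O)c(OC(C)=O)c2)c(OC(C)=O)c1
A1 | alternative 1 | 4-(benzyloxy)-2,6-dimethoxybenzene-1,3-diol | COc1cc(OCc2ccccc2)c(O)c(OC)c1O
A2 | alternative 1 | 4-fluoro-2,6-dimethoxybenzaldehyde | COc1cc(F)cc(OC)c1C=O
A3 | alternative 1 | 4,4'-{[4-(benzyloxy)-2,6-dimethoxy-1,3-phenylene]bis(oxy)}bis(2,6-dimethoxybenzaldehyde) | COc1cc(OCc2ccccc2)c(Oc2cc(OC)c(C=O)c(OC)c2)c(OC)c1Oc1cc(OC)c(C=O)c(OC)c1
A4 | alternative 1 | 4,4'-{[4-(benzyloxy)-2,6-dimethoxy-1,3-phenylene]bis(oxy)}bis(2,6-dimethoxyphenol) | COc1cc(OCc2ccccc2)c(Oc2cc(OC)c(O)c(OC)c2)c(OC)c1Oc1cc(OC)c(O)c(OC)c1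
A5 | alternative 2 | 3,5-dimethoxy-2,4-bis(3,4,5-trimethoxyphenoxy)phenol | COc1cc(O)c(Oc2cc(OC)c(OC)c(OC)c2)c(OC)c1Oc1cc(OC)c(OC)c(OC)c1
A6 | alternative 2 | 4-[3,5-dimethoxy-2,4-bis(3,4,5-trimethoxyphenoxy)phenoxy]-3-ethoxycyclobut-2-en-1-one (racemic) | CCOC1=CC(=O)C1Oc1cc(OC)c(Oc2cc(OC)c(OC)c(OC)c2)c(OC)c1Oc1cc(OC)c(OC)c(OC)c1
A7 | alternative 2 | ethoxyacetylene (ethoxyethyne) | CCOC#C
A8 | alternative 2 | 2-[3,5-dimethoxy-2,4-bis(3,4,5-trimethoxyphenoxy)phenoxy]-3,5-diethoxyphenol | CCOc1cc(O)c(Oc2cc(OC)c(Oc3cc(OC)c(OC)c(OC)c3)c(OC)c2Oc2cc(OC)c(OC)c(OC)c2)c(OCC)c1
A9 | alternative 3 | 3,4,5-trimethoxy-2-(trimethylsilyl)phenyl trifluoromethanesulfonate | COc1cc(OS(=O)(=O)C(F)(F)F)c([Si](C)(C)C)c(OC)c1OC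
A10 | alternative 3 | 3,4,5-trimethoxybenzyne (1,2-didehydro-3,4,5-trimethoxybenzene) | COC1=C(OC)C(OC)=CC#C1
A11 | alternative 3 | 1-(benzyloxy)-3,5-dimethoxy-2,4-bis(3,4,5-trimethoxyphenoxy)benzene | COc1cc(OCc2ccccc2)c(Oc2cc(OC)c(OC)c(OC)c2)c(OC)c1Oc1cc(OC)c(OC)c(OC)c1
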